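**Retrosynthetic overview**

- The strategy rests on the trans-2-aryl-3-(hydroxymethyl)-2,3-dihydrobenzofuran. C2 is a benzylic ether CH bonded to O1 and ring C; C3 is bonded to C3a of ring D and carries a CH2OH that is a reduced ester. The C2–C3 bond is therefore cut to a ring D aryldiazoacetate carbene (C3) and an O–CH2–ring C benzyl ether (C2).
- Peripheral disconnections: the C5 enal goes back to a C5 bromide (Heck). Each erythro aryloxyglycerol unit (ring B first, then ring A) goes back to a phenol, a chloroacetyl oxazolidinone and a silyl-protected hydroxybenzaldehyde (syn-aldol, Mitsunobu inversion at the benzylic carbinol, reductive release).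
- The diazo ester comes from 5-bromo-o-vanillin by one-carbon homologation and O-benzylation with a MOM-protected syringyl bromide.
- Ring order: rings A, B, C and D are bought as arenes; the furan ring O1–C2–C3–C3a–C7a is the only ring formed, in the key step.

Key step: step 9

Assumption: the (S)-phthalimido-tert-leucinate dirhodium catalyst is taken to deliver the (2R) benzylic centre, by analogy with closely related 5-bromo aryldiazoacetates; should the sense prove opposite, the (R)-catalyst is used with no other change.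

**Route**

Step 1
Reactants: 1 syringaldehyde
Product: 2 4-(methoxymethoxy)-3,5-dimethoxybenzaldehyde
Conditions: MOMCl, i-Pr2NEt, CH2Cl2, 0 °C to rt
Reagents that add atoms: chloromethyl methyl ether, COCCl
Why: Williamson-type O-alkylation of the phenol with the reactive α-chloro ether installs a methoxymethyl (MOM) acetal that should survive methoxide, hydride and the carbene step.

Step 2
Reactants: 2 4-(methoxymethoxy)-3,5-dimethoxybenzaldehyde
Product: 3 [4-(methoxymethoxy)-3,5-dimethoxyphenyl]methanol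
Conditions: NaBH4, MeOH, 0 °C
Reagents that add atoms: none
Why: Borohydride reduction of the aryl aldehyde gives the benzylic alcohol without touching the MOM acetal.

Step 3
Reactants: 3 [4-(methoxymethoxy)-3,5-dimethoxyphenyl]methanol
Product: 4 5-(bromomethyl)-1,3-dimethoxy-2-(methoxymethoxy)benzene
Conditions: CBr4, PPh3, CH2Cl2, 0 °C
Reagents that add atoms: carbon tetrabromide, BrC(Br)(Br)Br
Why: Appel bromination works under neutral conditions, so no HBr arises that could cleave the MOM acetal; the electron-rich bromide is used without storage.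

Step 4
Reactants: 5 5-bromo-2-hydroxy-3-methoxybenzaldehyde
Product: 6 5-bromo-3-methoxy-2-(methoxymethoxy)benzaldehyde
Conditions: MOMCl, i-Pr2NEt, CH2Cl2, 0 °C to rt
Reagents that add atoms: chloromethyl methyl ether, COCCl
Why: Williamson-type MOM protection of the ortho phenol prevents phenoxide formation, which would deactivate the aldehyde in the base-mediated condensation that follows.

Step 5
Reactants: 6 5-bromo-3-methoxy-2-(methoxymethoxy)benzaldehyde
Product: 7 5-bromo-1-methoxy-2-(methoxymethoxy)-3-[2-(methylsulfanyl)-2-(methylsulfinyl)ethenyl]benzene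
Conditions: CH3S(O)CH2SCH3, benzyltrimethylammonium hydroxide (40% in MeOH), THF, reflux
Reagents that add atoms: methyl (methylsulfanyl)methyl sulfoxide, CS(=O)CSC
Why: Knoevenagel-type condensation of the sulfinyl-stabilised carbanion with the non-enolisable aryl aldehyde gives the ketene dithioacetal S-oxide, a one-carbon homologue at the carboxyl oxidation level.

Step 6
Reactants: 7 5-bromo-1-methoxy-2-(methoxymethoxy)-3-[2-(methylsulfanyl)-2-(methylsulfinyl)ethenyl]benzene
Product: 8 methyl 2-(5-bromo-2-hydroxy-3-methoxyphenyl)acetate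
Conditions: HCl (2 M in MeOH), 0 to 40 °C; NaHCO3 before concentration
Reagents that add atoms: methanol, CO
Why: Acid methanolysis of the ketene dithioacetal S-oxide (Pummerer-type C-protonation, methanol addition and loss of both sulfur groups) gives the methyl arylacetate, and the same acid removes the MOM group while excess methanol holds the product as the open hydroxy ester and not the lactone.

Step 7
Reactants: 8 methyl 2-(5-bromo-2-hydroxy-3-methoxyphenyl)acetate; 4 5-(bromomethyl)-1,3-dimethoxy-2-(methoxymethoxy)benzene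
Product: 9 methyl 2-[5-bromo-3-methoxy-2-[[4-(methoxymethoxy)-3,5-dimethoxyphenyl]methoxy]phenyl]acetate
Conditions: K2CO3, DMF, rt
Reagents that add atoms: none
Why: Williamson ether synthesis, in which the phenoxide displaces the primary benzylic bromide while carbonate is too weak to enolise the arylacetate.

Step 8
Reactants: 9 methyl 2-[5-bromo-3-methoxy-2-[[4-(methoxymethoxy)-3,5-dimethoxyphenyl]methoxy]phenyl]acetate
Product: 10 methyl 2-diazo-2-[5-bromo-3-methoxy-2-[[4-(methoxymethoxy)-3,5-dimethoxyphenyl]methoxy]phenyl]acetate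
Conditions: 4-acetamidobenzenesulfonyl azide, DBU, MeCN, 0 °C to rt
Reagents that add atoms: 4-acetamidobenzenesulfonyl azide, CC(=O)Nc1ccc(cc1)S(=O)(=O)N=[N+]=[N-]
Why: Regitz diazo transfer to the DBU-generated arylacetate enolate is the standard entry to aryldiazoacetates and tolerates the aryl bromide and both acetal-type ethers.

Step 9
Reactants: 10 methyl 2-diazo-2-[5-bromo-3-methoxy-2-[[4-(methoxymethoxy)-3,5-dimethoxyphenyl]methoxy]phenyl]acetate
Product: 12 methyl (2R,3R)-5-bromo-7-methoxy-2-[4-(methoxymethoxy)-3,5-dimethoxyphenyl]-2,3-dihydro-1-benzofuran-3-carboxylate (trans ester), via cis-(2R,3S) ester 11 (not isolated)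
Conditions: Rh2(S-PTTL)4 [dirhodium tetrakis(N-phthaloyl-(S)-tert-leucinate)] (1 mol%), toluene, −60 °C, slow addition of 10; then NaOMe (0.2 equiv), MeOH, 0 °C
Reagents that add atoms: none
Why: Rh2(S-PTTL)4 expels N2 from 10, and the resulting donor–acceptor carbene on divalent rhodium inserts into one of the two enantiotopic O–CH2–ring C hydrogens through a concerted, asynchronous three-centre transition state with hydride-like transfer, forming the C2–C3 bond. The closest known reaction type is the enantioselective intramolecular C–H insertion of aryldiazoacetates into benzyl aryl ethers with phthalimido amino acid dirhodium carboxylates, which gives cis-2-aryl-2,3-dihydrobenzofuran-3-carboxylates; this ligand class is chosen because it suits methylene (not methine) benzylic ether sites. The furan ring closes by 1,5-insertion into the C–H bond five atoms from the carbene carbon, the only site open to a five-membered transition state, since the C7 methoxy group is meta to the carbene carbon and the MOM group is remote. C2 is set by the chiral carboxylate pocket, which selects one benzylic hydrogen (catalyst control), while C3 is first formed cis (11) and is then moved to the trans (2R,3R) arrangement of 12 by catalytic methoxide through the ester enolate, under thermodynamic control and without touching C2. The step needs chemoselectivity for insertion over carbene dimerisation and arene addition, which the doubly activated C–H bond (ether oxygen plus electron-rich ring C), slow addition and low temperature should secure; it also needs the equilibration to stop short of E1cB loss of the O1 phenoxide, which substoichiometric base at 0 °C should secure.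

Step 10
Reactants: 12 methyl (2R,3R)-5-bromo-7-methoxy-2-[4-(methoxymethoxy)-3,5-dimethoxyphenyl]-2,3-dihydro-1-benzofuran-3-carboxylate
Product: 13 [(2R,3S)-5-bromo-7-methoxy-2-[4-(methoxymethoxy)-3,5-dimethoxyphenyl]-2,3-dihydro-1-benzofuran-3-yl]methanol
Conditions: i-Bu2AlH, CH2Cl2, −78 to 0 °C; aq. potassium sodium tartrate
Reagents that add atoms: none
Why: Hydride reduction of the ester to the primary alcohol under non-basic conditions leaves C2, the aryl bromide and the MOM group untouched and removes the enolisable position at C3 for good (the descriptor changes to 3S only through priorities).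

Step 11
Reactants: 13 [(2R,3S)-5-bromo-7-methoxy-2-[4-(methoxymethoxy)-3,5-dimethoxyphenyl]-2,3-dihydro-1-benzofuran-3-yl]methanol
Product: 14 tert-butyldiphenylsilyl (TBDPS) ether of 13
Conditions: TBDPSCl, imidazole, DMF, rt
Reagents that add atoms: tert-butyl(chloro)diphenylsilane, CC(C)(C)[Si](Cl)(c1ccccc1)c1ccccc1
Why: Imidazole-promoted silylation of the primary alcohol gives an ether robust enough for the acidic MOM removal and for all later base, boron and hydride steps.

Step 12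
Reactants: 14 TBDPS ether of 13
Product: 15 ring C phenol, 4-[(2R,3S)-5-bromo-3-(TBDPS-oxymethyl)-7-methoxy-2,3-dihydro-1-benzofuran-2-yl]-2,6-dimethoxyphenol (its aryloxy group is written ArC–O below)
Conditions: HCl (0.5 M in MeOH–THF 1:1), 40 °C
Reagents that add atoms: none
Why: Acid-catalysed acetal methanolysis removes the phenolic MOM group far faster than the TBDPS ether is cleaved or the C2–O1 benzylic ether ionises.

Step 13
Reactants: 15 ring C phenol; 16 (4R)-4-benzyl-3-(chloroacetyl)-1,3-oxazolidin-2-one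
Product: 17 (4R)-4-benzyl-3-[2-(ArC–O)acetyl]-1,3-oxazolidin-2-one
Conditions: K2CO3, NaI (10 mol%), acetone, 50 °C
Reagents that add atoms: none
Why: Williamson alkylation, in which the α-halo imide (activated by in situ iodide exchange) is a primary, strongly SN2-active electrophile, so the hindered 2,6-dimethoxyphenoxide should couple at carbon and not at the imide carbonyl.

Step 14
Reactants: 1 syringaldehyde
Product: 18 4-(tert-butyldimethylsilyloxy)-3,5-dimethoxybenzaldehyde (TBS = tert-butyldimethylsilyl)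
Conditions: TBSCl, imidazole, DMF, rt
Reagents that add atoms: tert-butyl(chloro)dimethylsilane, CC(C)(C)[Si](C)(C)Cl
Why: Phenol silylation gives an aldehyde partner whose aryl silyl ether tolerates boron aldol, peroxide work-up and Mitsunobu conditions and can later be cleaved selectively in the presence of alkyl silyl ethers.

Step 15
Reactants: 17 (4R)-4-benzyl-3-[2-(ArC–O)acetyl]-1,3-oxazolidin-2-one; 18 4-(TBS-oxy)-3,5-dimethoxybenzaldehyde
Product: 20 syn-aldol imide (4R)-4-benzyl-3-[(2R,3S)-2-(ArC–O)-3-hydroxy-3-(4-TBS-oxy-3,5-dimethoxyphenyl)propanoyl]-1,3-oxazolidin-2-one, via Z-boron enolate 19 (not isolated)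
Conditions: Bu2BOTf, Et3N, CH2Cl2, −78 to 0 °C; then 18, −78 to 0 °C; pH 7 phosphate buffer, MeOH, H2O2, 0 °C
Reagents that add atoms: none
Why: Evans syn-aldol, in which the Z-boron enolate reacts through a chair Zimmerman–Traxler transition state on the face away from the auxiliary benzyl group, so the (R)-auxiliary sets the aryloxy carbon (the later 8S centre) and the syn carbinol (threo, to be inverted).

Step 16
Reactants: 20 syn-aldol imide
Product: 21 (4R)-4-benzyl-3-[(2R,3R)-2-(ArC–O)-3-(4-nitrobenzoyloxy)-3-(4-TBS-oxy-3,5-dimethoxyphenyl)propanoyl]-1,3-oxazolidin-2-one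
Conditions: 4-nitrobenzoic acid, PPh3, DIAD, THF, 0 °C to rt
Reagents that add atoms: 4-nitrobenzoic acid, OC(=O)c1ccc(cc1)[N+](=O)[O-]
Why: Mitsunobu reaction, in which SN2 displacement of the oxyphosphonium by the acidic carboxylate inverts the benzylic carbinol and turns the threo adduct into the erythro ester; the silylated para oxygen flanked by two methoxy groups is a weak donor, which should disfavour ionisation.

Step 17
Reactants: 21 erythro nitrobenzoate imide
Product: 22 erythro diol (1R,2S)-2-(ArC–O)-1-(4-TBS-oxy-3,5-dimethoxyphenyl)propane-1,3-diol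
Conditions: LiBH4, THF–MeOH (20:1), 0 °C to rt
Reagents that add atoms: none
Why: Borohydride reduction releases the acyl chain from the auxiliary as the primary alcohol and reductively cleaves the activated nitrobenzoate, leaving aryl bromide and silyl ethers intact; any aryl silyl ether lost here is restored in step 18.

Step 18
Reactants: 22 erythro diol
Product: 24 ring B phenol 4-[(1R,2S)-2-(ArC–O)-1,3-bis(TBS-oxy)propyl]-2,6-dimethoxyphenol (its aryloxy group is written ArB–O below), via tris-silyl ether 23 (not isolated)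
Conditions: TBSOTf, 2,6-lutidine, CH2Cl2, −78 to 0 °C; then K2CO3, MeOH–THF, rt
Reagents that add atoms: tert-butyldimethylsilyl trifluoromethanesulfonate, CC(C)(C)[Si](C)(C)OS(=O)(=O)C(F)(F)F
Why: Silyl triflate silylation caps both hydroxyls, and methanolic carbonate then cleaves only the aryl silyl ether (phenoxide leaving group), alkyl TBS and TBDPS ethers being inert to these conditions.

Step 19
Reactants: 24 ring B phenol; 16 (4R)-4-benzyl-3-(chloroacetyl)-1,3-oxazolidin-2-one
Product: 25 (4R)-4-benzyl-3-[2-(ArB–O)acetyl]-1,3-oxazolidin-2-one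
Conditions: K2CO3, NaI (10 mol%), acetone, 50 °C
Reagents that add atoms: none
Why: The same Williamson alkylation as in step 13, on the second 2,6-dimethoxyphenol, with all hydroxyls silylated.

Step 20
Reactants: 26 vanillin
Product: 27 3-methoxy-4-(triisopropylsilyloxy)benzaldehyde (TIPS = triisopropylsilyl)
Conditions: TIPSCl, imidazole, DMF, rt
Reagents that add atoms: chlorotri(propan-2-yl)silane, CC(C)[Si](Cl)(C(C)C)C(C)C
Why: Phenol silylation with the bulkier silyl group gives a ring A aryl ether that should withstand borohydride and the carbonate base of the later Heck step.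

Step 21
Reactants: 25 (4R)-4-benzyl-3-[2-(ArB–O)acetyl]-1,3-oxazolidin-2-one; 27 3-methoxy-4-(TIPS-oxy)benzaldehyde
Product: 29 syn-aldol imide (4R)-4-benzyl-3-[(2R,3S)-2-(ArB–O)-3-hydroxy-3-(3-methoxy-4-TIPS-oxyphenyl)propanoyl]-1,3-oxazolidin-2-one, via Z-boron enolate 28 (not isolated)
Conditions: Bu2BOTf, Et3N, CH2Cl2, −78 to 0 °C; then 27, −78 to 0 °C; pH 7 phosphate buffer, MeOH, H2O2, 0 °C
Reagents that add atoms: none
Why: Evans syn-aldol with the same auxiliary-controlled facial sense as step 15, the remote stereocentres having no say in the chair Zimmerman–Traxler transition state.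

Step 22
Reactants: 29 syn-aldol imide
Product: 30 (4R)-4-benzyl-3-[(2R,3R)-2-(ArB–O)-3-(4-nitrobenzoyloxy)-3-(3-methoxy-4-TIPS-oxyphenyl)propanoyl]-1,3-oxazolidin-2-one
Conditions: 4-nitrobenzoic acid, PPh3, DIAD, THF, 0 °C to rt
Reagents that add atoms: 4-nitrobenzoic acid, OC(=O)c1ccc(cc1)[N+](=O)[O-]
Why: Mitsunobu inversion of the only free hydroxyl converts the threo carbinol into the erythro ester by SN2 displacement.

Step 23
Reactants: 30 erythro nitrobenzoate imide
Product: 31 erythro diol (1R,2S)-2-(ArB–O)-1-(3-methoxy-4-TIPS-oxyphenyl)propane-1,3-diol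
Conditions: LiBH4, THF–MeOH (20:1), 0 °C to rt
Reagents that add atoms: none
Why: Borohydride reduction removes the auxiliary and the nitrobenzoate as in step 17, the hindered aryl TIPS ether and all alkyl silyl ethers being stable to the reagent.

Step 24
Reactants: 31 erythro diol
Product: 32 1,3-bis-O-TBS ether of 31 (aryl bromide with every hydroxyl silylated)
Conditions: TBSOTf, 2,6-lutidine, CH2Cl2, −78 to 0 °C
Reagents that add atoms: tert-butyldimethylsilyl trifluoromethanesulfonate, CC(C)(C)[Si](C)(C)OS(=O)(=O)C(F)(F)F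
Why: Silylation of both hydroxyls keeps the benzylic carbinol from being oxidised by arylpalladium species (alkoxide β-hydride elimination) in the coupling that follows.

Step 25
Reactants: 32 fully silylated aryl bromide
Product: 34 C5 (E)-3-oxoprop-1-enyl analogue of 32 (silylated target), via diethyl acetal 33 (not isolated)
Conditions: Pd(OAc)2 (5 mol%), acrolein diethyl acetal, Bu4NOAc, K2CO3, KCl, DMF, 90 °C; then 1 M HCl, THF, 0 °C
Reagents that add atoms: acrolein diethyl acetal, C=CC(OCC)OCC; water, O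
Why: Mizoroki–Heck reaction, in which zerovalent palladium formed in situ inserts into the C5–Br bond, syn-carbopalladation of the acetal-masked acrolein and β-hydride elimination toward the benzylic hydrogen give the (E)-cinnamyl acetal (the acetate and chloride additives steering elimination away from the acetal carbon), and brief dilute acid unmasks the enal.

Step 26
Reactants: 34 silylated target
Product: 35 target, (E)-3-[(2R,3S)-2-[4-[(1R,2S)-1,3-dihydroxy-1-[4-[(1R,2S)-1,3-dihydroxy-1-(4-hydroxy-3-methoxyphenyl)propan-2-yl]oxy-3,5-dimethoxyphenyl]propan-2-yl]oxy-3,5-dimethoxyphenyl]-3-(hydroxymethyl)-7-methoxy-2,3-dihydro-1-benzofuran-5-yl]prop-2-enal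
Conditions: Bu4NF, AcOH, THF, 0 °C to rt
Reagents that add atoms: none
Why: Fluoride-driven Si–O cleavage removes the TBDPS, the four TBS and the aryl TIPS groups in one operation, the acetic acid buffer keeping the phenol, the enal and the benzylic carbinols away from free base, and no stereocentre is touched.

**Compound list**

1 | syringaldehyde (4-hydroxy-3,5-dimethoxybenzaldehyde) | COc1cc(C=O)cc(OC)c1O | starting material
2 | 4-(methoxymethoxy)-3,5-dimethoxybenzaldehyde | COCOc1c(OC)cc(C=O)cc1OC | intermediate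
3 | [4-(methoxymethoxy)-3,5-dimethoxyphenyl]methanol | COCOc1c(OC)cc(CO)cc1OC | intermediate
4 | 5-(bromomethyl)-1,3-dimethoxy-2-(methoxymethoxy)benzene | COCOc1c(OC)cc(CBr)cc1OC | intermediate
5 | 5-bromo-2-hydroxy-3-methoxybenzaldehyde (5-bromo-o-vanillin; commercial, otherwise by bromination of o-vanillin) | COc1cc(Br)cc(C=O)c1O | starting material
6 | 5-bromo-3-methoxy-2-(methoxymethoxy)benzaldehyde | COCOc1c(OC)cc(Br)cc1C=O | intermediate
7 | 5-bromo-1-methoxy-2-(methoxymethoxy)-3-[2-(methylsulfanyl)-2-(methylsulfinyl)ethenyl]benzene (alkene isomers, racemic at sulfur) | COCOc1c(OC)cc(Br)cc1C=C(SC)S(C)=O | intermediate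
8 | methyl 2-(5-bromo-2-hydroxy-3-methoxyphenyl)acetate | COC(=O)Cc1cc(Br)cc(OC)c1O | intermediate
9 | methyl 2-[5-bromo-3-methoxy-2-[[4-(methoxymethoxy)-3,5-dimethoxyphenyl]methoxy]phenyl]acetate | COC(=O)Cc1cc(Br)cc(OC)c1OCc1cc(OC)c(OCOC)c(OC)c1 | intermediate
10 | methyl 2-diazo-2-[5-bromo-3-methoxy-2-[[4-(methoxymethoxy)-3,5-dimethoxyphenyl]methoxy]phenyl]acetate | COC(=O)C(=[N+]=[N-])c1cc(Br)cc(OC)c1OCc1cc(OC)c(OCOC)c(OC)c1 | intermediate
11 | methyl (2R,3S)-5-bromo-7-methoxy-2-[4-(methoxymethoxy)-3,5-dimethoxyphenyl]-2,3-dihydro-1-benzofuran-3-carboxylate (cis) | COCOc1c(OC)cc([C@@H]2Oc3c(OC)cc(Br)cc3[C@@H]2C(=O)OC)cc1OC | intermediate (not isolated)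
12 | methyl (2R,3R)-5-bromo-7-methoxy-2-[4-(methoxymethoxy)-3,5-dimethoxyphenyl]-2,3-dihydro-1-benzofuran-3-carboxylate (trans) | COCOc1c(OC)cc([C@@H]2Oc3c(OC)cc(Br)cc3[C@H]2C(=O)OC)cc1OC | intermediate
13 | [(2R,3S)-5-bromo-7-methoxy-2-[4-(methoxymethoxy)-3,5-dimethoxyphenyl]-2,3-dihydro-1-benzofuran-3-yl]methanol | COCOc1c(OC)cc([C@@H]2Oc3c(OC)cc(Br)cc3[C@H]2CO)cc1OC | intermediate
14 | tert-butyl[[(2R,3S)-5-bromo-7-methoxy-2-[4-(methoxymethoxy)-3,5-dimethoxyphenyl]-2,3-dihydro-1-benzofuran-3-yl]methoxy]diphenylsilane | COCOc1c(OC)cc([C@@H]2Oc3c(OC)cc(Br)cc3[C@H]2CO[Si](c4ccccc4)(c4ccccc4)C(C)(C)C)cc1OC | intermediate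
15 | 4-[(2R,3S)-5-bromo-3-[[tert-butyl(diphenyl)silyl]oxymethyl]-7-methoxy-2,3-dihydro-1-benzofuran-2-yl]-2,6-dimethoxyphenol (ring C phenol; aryloxy = ArC–O) | COc1cc([C@@H]2Oc3c(OC)cc(Br)cc3[C@H]2CO[Si](c4ccccc4)(c4ccccc4)C(C)(C)C)cc(OC)c1O | intermediate
16 | (4R)-4-benzyl-3-(chloroacetyl)-1,3-oxazolidin-2-one (commercial; otherwise one step from (R)-4-benzyl-1,3-oxazolidin-2-one and chloroacetyl chloride) | ClCC(=O)N1[C@H](Cc2ccccc2)COC1=O | starting material
17 | (4R)-4-benzyl-3-[2-(ArC–O)acetyl]-1,3-oxazolidin-2-one | COc1cc([C@@H]2Oc3c(OC)cc(Br)cc3[C@H]2CO[Si](c4ccccc4)(c4ccccc4)C(C)(C)C)cc(OC)c1OCC(=O)N1[C@H](Cc2ccccc2)COC1=O | intermediate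
18 | 4-[tert-butyl(dimethyl)silyl]oxy-3,5-dimethoxybenzaldehyde | CC(C)(C)[Si](C)(C)Oc1c(OC)cc(C=O)cc1OC | intermediate
19 | dibutylboron Z-enolate of 17 | COc1cc([C@@H]2Oc3c(OC)cc(Br)cc3[C@H]2CO[Si](c4ccccc4)(c4ccccc4)C(C)(C)C)cc(OC)c1O/C=C(\OB(CCCC)CCCC)N1[C@H](Cc2ccccc2)COC1=O | intermediate (not isolated)
20 | (4R)-4-benzyl-3-[(2R,3S)-2-(ArC–O)-3-hydroxy-3-(4-TBS-oxy-3,5-dimethoxyphenyl)propanoyl]-1,3-oxazolidin-2-one (syn, threo) | COc1cc([C@@H]2Oc3c(OC)cc(Br)cc3[C@H]2CO[Si](c4ccccc4)(c4ccccc4)C(C)(C)C)cc(OC)c1O[C@H]([C@@H](O)c5cc(OC)c(O[Si](C)(C)C(C)(C)C)c(OC)c5)C(=O)N1[C@H](Cc2ccccc2)COC1=O | intermediate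
21 | (4R)-4-benzyl-3-[(2R,3R)-2-(ArC–O)-3-(4-nitrobenzoyloxy)-3-(4-TBS-oxy-3,5-dimethoxyphenyl)propanoyl]-1,3-oxazolidin-2-one (erythro) | COc1cc([C@@H]2Oc3c(OC)cc(Br)cc3[C@H]2CO[Si](c4ccccc4)(c4ccccc4)C(C)(C)C)cc(OC)c1O[C@H]([C@H](OC(=O)c6ccc(cc6)[N+](=O)[O-])c5cc(OC)c(O[Si](C)(C)C(C)(C)C)c(OC)c5)C(=O)N1[C@H](Cc2ccccc2)COC1=O | intermediate
22 | (1R,2S)-2-(ArC–O)-1-(4-TBS-oxy-3,5-dimethoxyphenyl)propane-1,3-diol (erythro) | COc1cc([C@@H]2Oc3c(OC)cc(Br)cc3[C@H]2CO[Si](c4ccccc4)(c4ccccc4)C(C)(C)C)cc(OC)c1O[C@H]([C@H](O)c5cc(OC)c(O[Si](C)(C)C(C)(C)C)c(OC)c5)CO | intermediate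
23 | 1,3-bis-O-TBS ether of 22 (tris-silyl ether) | COc1cc([C@@H]2Oc3c(OC)cc(Br)cc3[C@H]2CO[Si](c4ccccc4)(c4ccccc4)C(C)(C)C)cc(OC)c1O[C@H]([C@H](O[Si](C)(C)C(C)(C)C)c5cc(OC)c(O[Si](C)(C)C(C)(C)C)c(OC)c5)CO[Si](C)(C)C(C)(C)C | intermediate (not isolated)
24 | 4-[(1R,2S)-2-(ArC–O)-1,3-bis(TBS-oxy)propyl]-2,6-dimethoxyphenol (ring B phenol; aryloxy = ArB–O) | COc1cc([C@@H]2Oc3c(OC)cc(Br)cc3[C@H]2CO[Si](c4ccccc4)(c4ccccc4)C(C)(C)C)cc(OC)c1O[C@H]([C@H](O[Si](C)(C)C(C)(C)C)c5cc(OC)c(O)c(OC)c5)CO[Si](C)(C)C(C)(C)C | intermediate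
25 | (4R)-4-benzyl-3-[2-(ArB–O)acetyl]-1,3-oxazolidin-2-one | COc1cc([C@@H]2Oc3c(OC)cc(Br)cc3[C@H]2CO[Si](c4ccccc4)(c4ccccc4)C(C)(C)C)cc(OC)c1O[C@H]([C@H](O[Si](C)(C)C(C)(C)C)c5cc(OC)c(OCC(=O)N6[C@H](Cc7ccccc7)COC6=O)c(OC)c5)CO[Si](C)(C)C(C)(C)C | intermediate
26 | vanillin (4-hydroxy-3-methoxybenzaldehyde) | COc1cc(C=O)ccc1O | starting material
27 | 3-methoxy-4-[tri(propan-2-yl)silyl]oxybenzaldehyde | COc1cc(C=O)ccc1O[Si](C(C)C)(C(C)C)C(C)C | intermediate
28 | dibutylboron Z-enolate of 25 | COc1cc([C@@H]2Oc3c(OC)cc(Br)cc3[C@H]2CO[Si](c4ccccc4)(c4ccccc4)C(C)(C)C)cc(OC)c1O[C@H]([C@H](O[Si](C)(C)C(C)(C)C)c5cc(OC)c(O/C=C(\OB(CCCC)CCCC)N6[C@H](Cc7ccccc7)COC6=O)c(OC)c5)CO[Si](C)(C)C(C)(C)C | intermediate (not isolated)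
29 | (4R)-4-benzyl-3-[(2R,3S)-2-(ArB–O)-3-hydroxy-3-(3-methoxy-4-TIPS-oxyphenyl)propanoyl]-1,3-oxazolidin-2-one (syn, threo) | COc1cc([C@@H]2Oc3c(OC)cc(Br)cc3[C@H]2CO[Si](c4ccccc4)(c4ccccc4)C(C)(C)C)cc(OC)c1O[C@H]([C@H](O[Si](C)(C)C(C)(C)C)c5cc(OC)c(O[C@H]([C@@H](O)c8ccc(O[Si](C(C)C)(C(C)C)C(C)C)c(OC)c8)C(=O)N6[C@H](Cc7ccccc7)COC6=O)c(OC)c5)CO[Si](C)(C)C(C)(C)C | intermediate
30 | (4R)-4-benzyl-3-[(2R,3R)-2-(ArB–O)-3-(4-nitrobenzoyloxy)-3-(3-methoxy-4-TIPS-oxyphenyl)propanoyl]-1,3-oxazolidin-2-one (erythro) | COc1cc([C@@H]2Oc3c(OC)cc(Br)cc3[C@H]2CO[Si](c4ccccc4)(c4ccccc4)C(C)(C)C)cc(OC)c1O[C@H]([C@H](O[Si](C)(C)C(C)(C)C)c5cc(OC)c(O[C@H]([C@H](OC(=O)c9ccc(cc9)[N+](=O)[O-])c8ccc(O[Si](C(C)C)(C(C)C)C(C)C)c(OC)c8)C(=O)N6[C@H](Cc7ccccc7)COC6=O)c(OC)c5)CO[Si](C)(C)C(C)(C)C | intermediate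
31 | (1R,2S)-2-(ArB–O)-1-(3-methoxy-4-TIPS-oxyphenyl)propane-1,3-diol (erythro) | COc1cc([C@@H]2Oc3c(OC)cc(Br)cc3[C@H]2CO[Si](c4ccccc4)(c4ccccc4)C(C)(C)C)cc(OC)c1O[C@H]([C@H](O[Si](C)(C)C(C)(C)C)c5cc(OC)c(O[C@H]([C@H](O)c8ccc(O[Si](C(C)C)(C(C)C)C(C)C)c(OC)c8)CO)c(OC)c5)CO[Si](C)(C)C(C)(C)C | intermediate
32 | 1,3-bis-O-TBS ether of 31 | COc1cc([C@@H]2Oc3c(OC)cc(Br)cc3[C@H]2CO[Si](c4ccccc4)(c4ccccc4)C(C)(C)C)cc(OC)c1O[C@H]([C@H](O[Si](C)(C)C(C)(C)C)c5cc(OC)c(O[C@H]([C@H](O[Si](C)(C)C(C)(C)C)c8ccc(O[Si](C(C)C)(C(C)C)C(C)C)c(OC)c8)CO[Si](C)(C)C(C)(C)C)c(OC)c5)CO[Si](C)(C)C(C)(C)C | intermediate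
33 | analogue of 32 with (E)-3,3-diethoxyprop-1-enyl at C5 in place of bromine | COc1cc([C@@H]2Oc3c(OC)cc(/C=C/C(OCC)OCC)cc3[C@H]2CO[Si](c4ccccc4)(c4ccccc4)C(C)(C)C)cc(OC)c1O[C@H]([C@H](O[Si](C)(C)C(C)(C)C)c5cc(OC)c(O[C@H]([C@H](O[Si](C)(C)C(C)(C)C)c8ccc(O[Si](C(C)C)(C(C)C)C(C)C)c(OC)c8)CO[Si](C)(C)C(C)(C)C)c(OC)c5)CO[Si](C)(C)C(C)(C)C | intermediate (not isolated)
34 | analogue of 32 with (E)-3-oxoprop-1-enyl at C5 in place of bromine (silylated target) | COc1cc([C@@H]2Oc3c(OC)cc(/C=C/C=O)cc3[C@H]2CO[Si](c4ccccc4)(c4ccccc4)C(C)(C)C)cc(OC)c1O[C@H]([C@H](O[Si](C)(C)C(C)(C)C)c5cc(OC)c(O[C@H]([C@H](O[Si](C)(C)C(C)(C)C)c8ccc(O[Si](C(C)C)(C(C)C)C(C)C)c(OC)c8)CO[Si](C)(C)C(C)(C)C)c(OC)c5)CO[Si](C)(C)C(C)(C)C | intermediate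
35 | (E)-3-[(2R,3S)-2-[4-[(1R,2S)-1,3-dihydroxy-1-[4-[(1R,2S)-1,3-dihydroxy-1-(4-hydroxy-3-methoxyphenyl)propan-2-yl]oxy-3,5-dimethoxyphenyl]propan-2-yl]oxy-3,5-dimethoxyphenyl]-3-(hydroxymethyl)-7-methoxy-2,3-dihydro-1-benzofuran-5-yl]prop-2-enal | COc1cc([C@@H](O)[C@H](CO)Oc2c(OC)cc([C@@H](O)[C@H](CO)Oc3c(OC)cc([C@@H]4Oc5c(OC)cc(/C=C/C=O)cc5[C@H]4CO)cc3OC)cc2OC)ccc1O | target

**Step count and risks**

Total step count: 26. Longest linear sequence: 21 steps (from 5 to 35 through steps 4–13, 15–19 and 21–26).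

Steps most likely to fail:

1. Step 9. The catalyst pocket may discriminate the two enantiotopic benzylic hydrogens only partly, and the methoxide equilibration may erode C2 through reversible E1cB opening of the furan ring. Fallback (auxiliary control added to catalyst control, with a separable diastereomer): it sets out from 9 and comes back at 13. Compound 9 is saponified (LiOH, THF–water) to the arylacetic acid F1. F1 is esterified (EDC·HCl, DMAP, CH2Cl2) with 2-hydroxy-1-(pyrrolidin-1-yl)propan-1-one to the lactamide ester F2, the lactamide enantiomer used being the one that furnishes (2R,3R)-F4. Diazo transfer as in step 8 gives the diazo ester F3. Insertion with Rh2(S-DOSP)4 [dirhodium tetrakis((S)-N-(4-dodecylphenylsulfonyl)prolinate)], followed by DBU equilibration if needed, gives the trans lactamide ester F4, which is freed of minor diastereomers by chromatography or crystallisation. LiBH4 reduction of F4 then gives 13.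

2. Step 16 (the same holds for step 22). The activated β-oxyphosphonium imide may undergo E2 dehydration to the α-aryloxy cinnamoyl imide, or the benzylic C–O bond may ionise so that inversion is no longer clean. Fallback (oxidation then chelation-controlled reduction in place of SN2 inversion): it sets out from 20 and comes back at 23. Compound 20 is reduced with LiBH4 to the threo diol F5, and the primary hydroxyl is silylated (TBSCl, imidazole) to the mono-silyl ether F6. Dess–Martin oxidation of the benzylic carbinol gives the α-aryloxy ketone F7. Reduction with Zn(BH4)2 in Et2O at −20 °C, with zinc bridging the ketone and aryloxy oxygens and hydride entering from the side of the C–H bond (Cram chelate model), should give the erythro alcohol F8. TBSOTf and 2,6-lutidine convert F8 into 23, which is carried on as in step 18.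

3. Step 25. Oxidative addition into the electron-rich C5–Br bond may be sluggish, and β-hydride elimination toward the acetal carbon may divert material to the saturated ester. Fallback (cross-coupling with a preformed vinyl partner in place of olefin insertion): it sets out from 32 and comes back at 33. Suzuki–Miyaura coupling of 32 with (E)-2-(3,3-diethoxyprop-1-en-1-yl)-4,4,5,5-tetramethyl-1,3,2-dioxaborolane [Pd(dppf)Cl2, K3PO4, dioxane–water, 80 °C] fixes regiochemistry and alkene geometry in the reagent and gives 33, which the same dilute acid treatment converts into 34.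

**Further compounds**

F1 | step 9 | 2-[5-bromo-3-methoxy-2-[[4-(methoxymethoxy)-3,5-dimethoxyphenyl]methoxy]phenyl]acetic acid | COCOc1c(OC)cc(COc2c(OC)cc(Br)cc2CC(=O)O)cc1OC
F2 | step 9 | 1-oxo-1-(pyrrolidin-1-yl)propan-2-yl 2-[5-bromo-3-methoxy-2-[[4-(methoxymethoxy)-3,5-dimethoxyphenyl]methoxy]phenyl]acetate (the lactamide, a single enantiomer, is drawn without its configuration throughout F2–F4) | COCOc1c(OC)cc(COc2c(OC)cc(Br)cc2CC(=O)OC(C)C(=O)N2CCCC2)cc1OC
F3 | step 9 | 1-oxo-1-(pyrrolidin-1-yl)propan-2-yl 2-diazo-2-[5-bromo-3-methoxy-2-[[4-(methoxymethoxy)-3,5-dimethoxyphenyl]methoxy]phenyl]acetate | COCOc1c(OC)cc(COc2c(OC)cc(Br)cc2C(=[N+]=[N-])C(=O)OC(C)C(=O)N2CCCC2)cc1OC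
F4 | step 9 | 1-oxo-1-(pyrrolidin-1-yl)propan-2-yl (2R,3R)-5-bromo-7-methoxy-2-[4-(methoxymethoxy)-3,5-dimethoxyphenyl]-2,3-dihydro-1-benzofuran-3-carboxylate | COCOc1c(OC)cc([C@@H]2Oc3c(OC)cc(Br)cc3[C@H]2C(=O)OC(C)C(=O)N2CCCC2)cc1OC
F5 | step 16 | (1S,2S)-2-(ArC–O)-1-(4-TBS-oxy-3,5-dimethoxyphenyl)propane-1,3-diol (threo) | COc1cc([C@@H]2Oc3c(OC)cc(Br)cc3[C@H]2CO[Si](c4ccccc4)(c4ccccc4)C(C)(C)C)cc(OC)c1O[C@H]([C@@H](O)c5cc(OC)c(O[Si](C)(C)C(C)(C)C)c(OC)c5)CO
F6 | step 16 | (1S,2S)-2-(ArC–O)-3-(TBS-oxy)-1-(4-TBS-oxy-3,5-dimethoxyphenyl)propan-1-ol (threo) | COc1cc([C@@H]2Oc3c(OC)cc(Br)cc3[C@H]2CO[Si](c4ccccc4)(c4ccccc4)C(C)(C)C)cc(OC)c1O[C@H]([C@@H](O)c5cc(OC)c(O[Si](C)(C)C(C)(C)C)c(OC)c5)CO[Si](C)(C)C(C)(C)C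
F7 | step 16 | (2S)-2-(ArC–O)-3-(TBS-oxy)-1-(4-TBS-oxy-3,5-dimethoxyphenyl)propan-1-one | COc1cc([C@@H]2Oc3c(OC)cc(Br)cc3[C@H]2CO[Si](c4ccccc4)(c4ccccc4)C(C)(C)C)cc(OC)c1O[C@H](C(=O)c5cc(OC)c(O[Si](C)(C)C(C)(C)C)c(OC)c5)CO[Si](C)(C)C(C)(C)C
F8 | step 16 | (1R,2S)-2-(ArC–O)-3-(TBS-oxy)-1-(4-TBS-oxy-3,5-dimethoxyphenyl)propan-1-ol (erythro) | COc1cc([C@@H]2Oc3c(OC)cc(Br)cc3[C@H]2CO[Si](c4ccccc4)(c4ccccc4)C(C)(C)C)cc(OC)c1O[C@H]([C@H](O)c5cc(OC)c(O[Si](C)(C)C(C)(C)C)c(OC)c5)CO[Si](C)(C)C(C)(C)C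
F0 | step 25 | none | none
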